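The route rests on closing the hydroxylated trimethylcyclohexene ring (ring B, carotenoid atoms C1–C6) between the carbinol carbon C3 and the allylic methylene C4. The deconjugated C5=C6/C7H2/C8=O array of the target makes C4 the δ-terminus of a latent 2,4-dienoate, so C3 and C4 are both acceptor carbons; a samarium ketyl generated from a C3 aldehyde joins them in a vinylogous 6-endo reductive cyclization. One operation gives the ring, the carbinol, the tetrasubstituted alkene and the CH2–CO handle from an acyclic, achiral aldehyde–dienoate. A lipase then selects the 3R series, and a Liebeskind–Srogl acylation of a C29 stannyl polyene built from (R)-α-ionone completes the carotenoid.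

Key step: step 5

Remark: carotenoid numbering is used (ring B = C1–C6 of the hydroxylated cyclohex-1-enyl end that carries C7H2–C8=O, ring E = C1'–C6' of the cyclohex-2-enyl end, C19 = the hydroxymethyl carbon on C9); (R)-α-ionone of enantiopure natural grade is assumed to be purchasable, and all polyenes are handled under argon in the dark.

Step 1
Reactants: 1 2,2-dimethylpent-4-enal; 2 ethyl diazoacetate
Product: 3 ethyl 4,4-dimethyl-3-oxohept-6-enoate
Conditions: SnCl2 (10 mol%), CH2Cl2, 0 °C to rt
Reagents that add atoms: none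
Why: Roskamp reaction, in which the diazo carbon adds to the Lewis acid-activated, non-enolisable aldehyde and a 1,2-hydride shift with loss of N2 should give the β-keto ester directly.

Step 2
Reactants: 3 ethyl 4,4-dimethyl-3-oxohept-6-enoate
Product: 4 ethyl (2Z)-4,4-dimethyl-3-{[(trifluoromethyl)sulfonyl]oxy}hepta-2,6-dienoate
Conditions: Tf2O, aq. LiOH, toluene, 5 °C
Reagents that add atoms: trifluoromethanesulfonic anhydride, O=S(=O)(OS(=O)(=O)C(F)(F)F)C(F)(F)F
Why: O-sulfonylation of the chelated lithium enolate of the β-keto ester should give the enol triflate with the triflate cis to the ester (Z), the tertiary alkyl group taking the less crowded position.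

Step 3
Reactants: 4 ethyl (2Z)-4,4-dimethyl-3-{[(trifluoromethyl)sulfonyl]oxy}hepta-2,6-dienoate
Product: 6 ethyl (2Z)-4,4-dimethyl-6-oxo-3-{[(trifluoromethyl)sulfonyl]oxy}hex-2-enoate, via secondary ozonide 5 (not isolated)
Conditions: O3, CH2Cl2, −78 °C (Sudan Red end point); then PPh3, −78 °C to rt
Reagents that add atoms: ozone, [O-][O+]=O
Why: Ozonolysis with reductive work-up, in which electrophilic ozone should cleave only the terminal vinyl group because the triflyloxy-acrylate double bond is strongly deactivated.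

Step 4
Reactants: 6 ethyl (2Z)-4,4-dimethyl-6-oxo-3-{[(trifluoromethyl)sulfonyl]oxy}hex-2-enoate; 7 4,4,5,5-tetramethyl-2-(prop-1-en-2-yl)-1,3,2-dioxaborolane
Product: 8 ethyl (2E)-4,4-dimethyl-6-oxo-3-(prop-1-en-2-yl)hex-2-enoate
Conditions: Pd(OAc)2 (3 mol%), SPhos, K3PO4, THF/H2O, 40 °C
Reagents that add atoms: none
Why: Suzuki–Miyaura coupling of the enol triflate with retention of alkene geometry should install the isopropenyl group cis to the ester and complete the 2,4-dienoate, the aldehyde being tolerated by the mild phosphate base.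

Step 5
Reactants: 8 ethyl (2E)-4,4-dimethyl-6-oxo-3-(prop-1-en-2-yl)hex-2-enoate
Product: 9 ethyl 2-[(4RS)-4-hydroxy-2,6,6-trimethylcyclohex-1-en-1-yl]acetate (racemate)
Conditions: SmI2 (2.5 equiv), t-BuOH (3 equiv), THF (0.01 M), −78 to −20 °C
Reagents that add atoms: none
Why: SmI2 reduces the aldehyde of 8 to a samarium ketyl (polarity reversal at C3), which adds to C4, the unsubstituted δ-terminus of the 2,4-dienoate; a second electron transfer turns the C5–C6–C7 allyl radical into a samarium dienolate that t-BuOH protonates kinetically at the α-carbon C7, leaving the tetrasubstituted C5=C6 bond out of conjugation as in the target. The closest known reaction type is the SmI2 ketyl–olefin (aldehyde–enoate) reductive cyclization, used here in its vinylogous 1,6-sense. Ring B (C1–C6) closes in the 6-endo-trig mode, because 5-exo attack at C5 would build a quaternary centre and an unstabilised primary radical, and attack at the α-carbon C7 is polarity-mismatched. The new stereocentre C3 is formed without bias, since 8 is achiral and no chiral element is present, so 9 should be racemic and the 3R series is selected in step 6. The step needs δ-regioselectivity and α-protonation, secured by the terminal CH2 and by the kinetic behaviour of dienolates, and chemoselectivity over pinacol coupling, secured by high dilution at low temperature. Both geometries of the C6=C7 bond would converge on 9 because C7 becomes a methylene group.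

Step 6
Reactants: 9 ethyl 2-[(4RS)-4-hydroxy-2,6,6-trimethylcyclohex-1-en-1-yl]acetate
Product: 10 ethyl 2-[(4R)-4-(acetyloxy)-2,6,6-trimethylcyclohex-1-en-1-yl]acetate
Conditions: lipase PS (Burkholderia cepacia, immobilised), vinyl acetate, t-BuOMe, 30 °C, stopped at half conversion; chromatography
Reagents that add atoms: vinyl acetate, CC(=O)OC=C
Why: Lipase-catalysed kinetic resolution by irreversible transesterification, in which the enzyme should acylate the enantiomer whose larger ring arm (the CH2–CMe2 side) fits its large pocket, that is the 4R alcohol (3R in carotenoid numbering), while the 4S alcohol stays behind and is removed.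

Step 7
Reactants: 10 ethyl 2-[(4R)-4-(acetyloxy)-2,6,6-trimethylcyclohex-1-en-1-yl]acetate
Product: 11 S-phenyl 2-[(4R)-4-hydroxy-2,6,6-trimethylcyclohex-1-en-1-yl]ethanethioate
Conditions: AlMe3 (4 equiv), PhSH (4 equiv), CH2Cl2, 0 °C to rt; aq. KNaC4H4O6 (potassium sodium tartrate)
Reagents that add atoms: thiophenol, Sc1ccccc1
Why: Aluminium thiolate-mediated ester-to-thioester exchange should convert the ethyl ester into the S-phenyl thioester and at the same time transfer the acetyl group to thiolate, freeing the carbinol without acid or base that could move the ring double bond.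

Step 8
Reactants: 12 (R)-α-ionone, (3E)-4-[(1R)-2,6,6-trimethylcyclohex-2-en-1-yl]but-3-en-2-one; 13 triethyl phosphonoacetate
Product: 15 ethyl (2E,4E)-3-methyl-5-[(1R)-2,6,6-trimethylcyclohex-2-en-1-yl]penta-2,4-dienoate, via sodium phosphonate carbanion 14 (not isolated)
Conditions: NaH, THF, 0 °C; then 12, rt to 50 °C; chromatography
Reagents that add atoms: none
Why: Horner–Wadsworth–Emmons olefination of the methyl ketone should give mainly the 2E dienoate (the 2Z isomer is removed), and the weakly basic phosphonate anion should leave the C6' stereocentre intact.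

Step 9
Reactants: 15 ethyl (2E,4E)-3-methyl-5-[(1R)-2,6,6-trimethylcyclohex-2-en-1-yl]penta-2,4-dienoate
Product: 16 ethyl (2E,4E)-3-methyl-5-[(1R)-2,6,6-trimethyl-4-oxocyclohex-2-en-1-yl]penta-2,4-dienoate
Conditions: t-BuOOH (aq., 5 equiv), Rh2(cap)4 (dirhodium tetracaprolactamate, 1 mol%), ClCH2CH2Cl, 40 °C
Reagents that add atoms: tert-butyl hydroperoxide, CC(C)(C)OO
Why: Radical allylic oxidation, in which the tert-butylperoxyl radical should abstract hydrogen from the unhindered ring CH2 next to the trisubstituted alkene and the mixed peroxide collapses to the enone, without base so that C6' is not epimerised.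

Step 10
Reactants: 16 ethyl (2E,4E)-3-methyl-5-[(1R)-2,6,6-trimethyl-4-oxocyclohex-2-en-1-yl]penta-2,4-dienoate
Product: 17 ethyl (2E,4E)-5-[(1R,4R)-4-hydroxy-2,6,6-trimethylcyclohex-2-en-1-yl]-3-methylpenta-2,4-dienoate
Conditions: (S)-2-methyl-CBS-oxazaborolidine (20 mol%), catecholborane, toluene, −78 °C
Reagents that add atoms: none
Why: Corey–Bakshi–Shibata reduction, in which the (S)-oxazaborolidine binds the ring ketone with the alkene arm as the large substituent and should deliver hydride to the face that gives the 4R (3'R) allylic alcohol trans to the side chain, the ester being inert and any cis diastereomer separable.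

Step 11
Reactants: 17 ethyl (2E,4E)-5-[(1R,4R)-4-hydroxy-2,6,6-trimethylcyclohex-2-en-1-yl]-3-methylpenta-2,4-dienoate
Product: 18 (2E,4E)-5-[(1R,4R)-4-hydroxy-2,6,6-trimethylcyclohex-2-en-1-yl]-3-methylpenta-2,4-dien-1-ol
Conditions: i-Bu2AlH (3.5 equiv), CH2Cl2, −78 °C; aq. KNaC4H4O6
Reagents that add atoms: none
Why: 1,2-Reduction of the conjugated ester by the aluminium hydride should give the primary dienylic alcohol without touching the alkenes.

Step 12
Reactants: 18 (2E,4E)-5-[(1R,4R)-4-hydroxy-2,6,6-trimethylcyclohex-2-en-1-yl]-3-methylpenta-2,4-dien-1-ol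
Product: 19 [(2E,4E)-5-[(1R,4R)-4-hydroxy-2,6,6-trimethylcyclohex-2-en-1-yl]-3-methylpenta-2,4-dien-1-yl](triphenyl)phosphonium bromide
Conditions: PPh3·HBr (1.0 equiv), MeOH/CH2Cl2, 0 °C to rt
Reagents that add atoms: triphenylphosphine hydrobromide, [Br-].[PH+](c1ccccc1)(c1ccccc1)c1ccccc1
Why: Wittig salt formation, in which the primary pentadienylic alcohol ionises under the mildly acidic conditions and PPh3 captures the delocalised cation at its primary terminus, while the far less ionisable ring allylic alcohol should survive at low temperature.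

Step 13
Reactants: 19 [(2E,4E)-5-[(1R,4R)-4-hydroxy-2,6,6-trimethylcyclohex-2-en-1-yl]-3-methylpenta-2,4-dien-1-yl](triphenyl)phosphonium bromide; 20 (2E,4E,6E)-2,7-dimethylocta-2,4,6-trienedial
Product: 22 (2E,4E,6E,8E,10E,12E)-13-[(1R,4R)-4-hydroxy-2,6,6-trimethylcyclohex-2-en-1-yl]-2,7,11-trimethyltrideca-2,4,6,8,10,12-hexaenal, via C15 phosphorus ylide 21 (not isolated)
Conditions: 20 (2 equiv), NaOMe, MeOH/CH2Cl2, 0 °C to rt; then heptane, reflux (Z to E equilibration)
Reagents that add atoms: none
Why: Wittig reaction of the semistabilised ylide with one aldehyde of the excess symmetrical dialdehyde, the monoadduct being a less electrophilic polyenal and the hindered Z isomer at the new double bond reverting to E on heating.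

Step 14
Reactants: 22 (2E,4E,6E,8E,10E,12E)-13-[(1R,4R)-4-hydroxy-2,6,6-trimethylcyclohex-2-en-1-yl]-2,7,11-trimethyltrideca-2,4,6,8,10,12-hexaenal
Product: 23 (2E,4E,6E,8E,10E,12E)-13-[(1R,4R)-4-hydroxy-2,6,6-trimethylcyclohex-2-en-1-yl]-2,7,11-trimethyltrideca-2,4,6,8,10,12-hexaen-1-ol
Conditions: NaBH4, EtOH/THF, 0 °C
Reagents that add atoms: none
Why: Borohydride 1,2-reduction of the polyenal should give the primary polyenylic alcohol cleanly.

Step 15
Reactants: 23 (2E,4E,6E,8E,10E,12E)-13-[(1R,4R)-4-hydroxy-2,6,6-trimethylcyclohex-2-en-1-yl]-2,7,11-trimethyltrideca-2,4,6,8,10,12-hexaen-1-ol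
Product: 24 [(2E,4E,6E,8E,10E,12E)-13-[(1R,4R)-4-hydroxy-2,6,6-trimethylcyclohex-2-en-1-yl]-2,7,11-trimethyltrideca-2,4,6,8,10,12-hexaen-1-yl](triphenyl)phosphonium bromide
Conditions: PPh3·HBr (1.0 equiv), CH2Cl2/MeOH, −10 °C to rt, dark
Reagents that add atoms: triphenylphosphine hydrobromide, [Br-].[PH+](c1ccccc1)(c1ccccc1)c1ccccc1
Why: Wittig salt formation as in step 12, the polyenylic cation being far more easily formed than the ring allylic one, so that phosphine capture at the primary terminus should be selective.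

Step 16
Reactants: 25 4-bromofuran-2(5H)-one; 26 hexabutyldistannane
Product: 27 4-(tributylstannyl)furan-2(5H)-one
Conditions: Pd(PPh3)4 (5 mol%), toluene, 90 °C
Reagents that add atoms: none
Why: Stille-type stannylation, in which zerovalent palladium inserts into the activated vinyl bromide, the distannane transmetalates and reductive elimination should give the vinylstannane.

Step 17
Reactants: 27 4-(tributylstannyl)furan-2(5H)-one
Product: 28 4-(tributylstannyl)-2,5-dihydrofuran-2-ol (lactol, both configurations at the hemiacetal carbon)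
Conditions: i-Bu2AlH (1.1 equiv), CH2Cl2, −78 °C; MeOH, aq. KNaC4H4O6
Reagents that add atoms: none
Why: Half-reduction of the butenolide at low temperature should stop at the aluminium hemiacetal, which gives the lactol on neutral work-up, the ring holding the future C19 oxygen and C11 cis on the stannylated double bond.

Step 18
Reactants: 24 [(2E,4E,6E,8E,10E,12E)-13-[(1R,4R)-4-hydroxy-2,6,6-trimethylcyclohex-2-en-1-yl]-2,7,11-trimethyltrideca-2,4,6,8,10,12-hexaen-1-yl](triphenyl)phosphonium bromide; 28 4-(tributylstannyl)-2,5-dihydrofuran-2-ol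
Product: 30 (2E,4E,6E,8E,10E,12E,14E,16E)-17-[(1R,4R)-4-hydroxy-2,6,6-trimethylcyclohex-2-en-1-yl]-6,11,15-trimethyl-2-(tributylstannyl)heptadeca-2,4,6,8,10,12,14,16-octaen-1-ol, via C25 phosphorus ylide 29 (not isolated)
Conditions: NaOMe (3 equiv), CH2Cl2/MeOH, −10 °C to rt; then EtOAc, 60 °C, dark (Z to E equilibration)
Reagents that add atoms: none
Why: Wittig reaction of the ylide with the lactol, which reacts through its open hydroxy-enal form under base, so that the ring-derived geometry of the C9=C10 bond (CH2OH cis to C11) is kept and the hindered 11Z isomer should equilibrate to 11E on warming.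

Step 19
Reactants: 30 (2E,4E,6E,8E,10E,12E,14E,16E)-17-[(1R,4R)-4-hydroxy-2,6,6-trimethylcyclohex-2-en-1-yl]-6,11,15-trimethyl-2-(tributylstannyl)heptadeca-2,4,6,8,10,12,14,16-octaen-1-ol; 11 S-phenyl 2-[(4R)-4-hydroxy-2,6,6-trimethylcyclohex-1-en-1-yl]ethanethioate
Product: 31 siphonaxanthin, all-E-(3R,3'R,6'R)-3,19,3'-trihydroxy-7,8-dihydro-β,ε-caroten-8-one
Conditions: Pd2(dba)3 (5 mol%), tri(2-furyl)phosphine, CuOP(O)Ph2 (copper diphenylphosphinate, monovalent copper, 1.5 equiv), THF, rt, dark
Reagents that add atoms: none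
Why: Liebeskind–Srogl coupling, in which zerovalent palladium inserts into the acyl–sulfur bond, the copper carboxylate takes up thiolate and promotes transmetalation of the vinylstannane with retention of the C9=C10 geometry, and reductive elimination should form the C8–C9 bond under neutral conditions that tolerate the three free hydroxyl groups and the enolisable ketone.

Compound list
1 | 2,2-dimethylpent-4-enal | C=CCC(C)(C)C=O | starting material
2 | ethyl diazoacetate | CCOC(=O)C=[N+]=[N-] | starting material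
3 | ethyl 4,4-dimethyl-3-oxohept-6-enoate | CCOC(=O)CC(=O)C(C)(C)CC=C | intermediate
4 | ethyl (2Z)-4,4-dimethyl-3-{[(trifluoromethyl)sulfonyl]oxy}hepta-2,6-dienoate | CCOC(=O)/C=C(\OS(=O)(=O)C(F)(F)F)C(C)(C)CC=C | intermediate
5 | ethyl (2Z)-4,4-dimethyl-5-(1,2,4-trioxolan-3-yl)-3-{[(trifluoromethyl)sulfonyl]oxy}pent-2-enoate (secondary ozonide, not isolated) | CCOC(=O)/C=C(\OS(=O)(=O)C(F)(F)F)C(C)(C)CC1OCOO1 | intermediate
6 | ethyl (2Z)-4,4-dimethyl-6-oxo-3-{[(trifluoromethyl)sulfonyl]oxy}hex-2-enoate | CCOC(=O)/C=C(\OS(=O)(=O)C(F)(F)F)C(C)(C)CC=O | intermediate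
7 | 4,4,5,5-tetramethyl-2-(prop-1-en-2-yl)-1,3,2-dioxaborolane | CC(=C)B1OC(C)(C)C(C)(C)O1 | starting material
8 | ethyl (2E)-4,4-dimethyl-6-oxo-3-(prop-1-en-2-yl)hex-2-enoate | CCOC(=O)/C=C(\C(C)=C)C(C)(C)CC=O | intermediate
9 | ethyl 2-[(4RS)-4-hydroxy-2,6,6-trimethylcyclohex-1-en-1-yl]acetate (racemate) | CCOC(=O)CC1=C(C)CC(O)CC1(C)C | intermediate
10 | ethyl 2-[(4R)-4-(acetyloxy)-2,6,6-trimethylcyclohex-1-en-1-yl]acetate | CCOC(=O)CC1=C(C)C[C@@H](OC(C)=O)CC1(C)C | intermediate
11 | S-phenyl 2-[(4R)-4-hydroxy-2,6,6-trimethylcyclohex-1-en-1-yl]ethanethioate | O=C(CC1=C(C)C[C@@H](O)CC1(C)C)Sc1ccccc1 | intermediate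
12 | (R)-α-ionone, (3E)-4-[(1R)-2,6,6-trimethylcyclohex-2-en-1-yl]but-3-en-2-one | CC1=CCCC(C)(C)[C@H]1/C=C/C(C)=O | starting material
13 | triethyl phosphonoacetate | CCOC(=O)CP(=O)(OCC)OCC | starting material
14 | sodium salt of the triethyl phosphonoacetate carbanion (not isolated) | CCOC(=O)[CH-]P(=O)(OCC)OCC.[Na+] | intermediate
15 | ethyl (2E,4E)-3-methyl-5-[(1R)-2,6,6-trimethylcyclohex-2-en-1-yl]penta-2,4-dienoate | CC1=CCCC(C)(C)[C@H]1/C=C/C(C)=C/C(=O)OCC | intermediate
16 | ethyl (2E,4E)-3-methyl-5-[(1R)-2,6,6-trimethyl-4-oxocyclohex-2-en-1-yl]penta-2,4-dienoate | CC1=CC(=O)CC(C)(C)[C@H]1/C=C/C(C)=C/C(=O)OCC | intermediate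
17 | ethyl (2E,4E)-5-[(1R,4R)-4-hydroxy-2,6,6-trimethylcyclohex-2-en-1-yl]-3-methylpenta-2,4-dienoate | CC1=C[C@H](O)CC(C)(C)[C@H]1/C=C/C(C)=C/C(=O)OCC | intermediate
18 | (2E,4E)-5-[(1R,4R)-4-hydroxy-2,6,6-trimethylcyclohex-2-en-1-yl]-3-methylpenta-2,4-dien-1-ol | CC1=C[C@H](O)CC(C)(C)[C@H]1/C=C/C(C)=C/CO | intermediate
19 | [(2E,4E)-5-[(1R,4R)-4-hydroxy-2,6,6-trimethylcyclohex-2-en-1-yl]-3-methylpenta-2,4-dien-1-yl](triphenyl)phosphonium bromide | CC1=C[C@H](O)CC(C)(C)[C@H]1/C=C/C(C)=C/C[P+](c1ccccc1)(c1ccccc1)c1ccccc1.[Br-] | intermediate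
20 | (2E,4E,6E)-2,7-dimethylocta-2,4,6-trienedial | O=C/C(C)=C/C=C/C=C(C)/C=O | starting material
21 | ylide of 19, (2E,4E)-5-[(1R,4R)-4-hydroxy-2,6,6-trimethylcyclohex-2-en-1-yl]-3-methylpenta-2,4-dienylidene(triphenyl)phosphorane (not isolated) | CC1=C[C@H](O)CC(C)(C)[C@H]1/C=C/C(C)=C/C=P(c1ccccc1)(c1ccccc1)c1ccccc1 | intermediate
22 | (2E,4E,6E,8E,10E,12E)-13-[(1R,4R)-4-hydroxy-2,6,6-trimethylcyclohex-2-en-1-yl]-2,7,11-trimethyltrideca-2,4,6,8,10,12-hexaenal | CC1=C[C@H](O)CC(C)(C)[C@H]1/C=C/C(C)=C/C=C/C(C)=C/C=C/C=C(C)/C=O | intermediate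
23 | (2E,4E,6E,8E,10E,12E)-13-[(1R,4R)-4-hydroxy-2,6,6-trimethylcyclohex-2-en-1-yl]-2,7,11-trimethyltrideca-2,4,6,8,10,12-hexaen-1-ol | CC1=C[C@H](O)CC(C)(C)[C@H]1/C=C/C(C)=C/C=C/C(C)=C/C=C/C=C(C)/CO | intermediate
24 | [(2E,4E,6E,8E,10E,12E)-13-[(1R,4R)-4-hydroxy-2,6,6-trimethylcyclohex-2-en-1-yl]-2,7,11-trimethyltrideca-2,4,6,8,10,12-hexaen-1-yl](triphenyl)phosphonium bromide | CC1=C[C@H](O)CC(C)(C)[C@H]1/C=C/C(C)=C/C=C/C(C)=C/C=C/C=C(C)/C[P+](c1ccccc1)(c1ccccc1)c1ccccc1.[Br-] | intermediate
25 | 4-bromofuran-2(5H)-one | O=C1C=C(Br)CO1 | starting material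
26 | hexabutyldistannane | CCCC[Sn](CCCC)(CCCC)[Sn](CCCC)(CCCC)CCCC | starting material
27 | 4-(tributylstannyl)furan-2(5H)-one | O=C1C=C(CO1)[Sn](CCCC)(CCCC)CCCC | intermediate
28 | 4-(tributylstannyl)-2,5-dihydrofuran-2-ol (both configurations at the hemiacetal carbon) | OC1C=C(CO1)[Sn](CCCC)(CCCC)CCCC | intermediate
29 | ylide of 24, (2E,4E,6E,8E,10E,12E)-13-[(1R,4R)-4-hydroxy-2,6,6-trimethylcyclohex-2-en-1-yl]-2,7,11-trimethyltrideca-2,4,6,8,10,12-hexaenylidene(triphenyl)phosphorane (not isolated) | CC1=C[C@H](O)CC(C)(C)[C@H]1/C=C/C(C)=C/C=C/C(C)=C/C=C/C=C(C)/C=P(c1ccccc1)(c1ccccc1)c1ccccc1 | intermediate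
30 | (2E,4E,6E,8E,10E,12E,14E,16E)-17-[(1R,4R)-4-hydroxy-2,6,6-trimethylcyclohex-2-en-1-yl]-6,11,15-trimethyl-2-(tributylstannyl)heptadeca-2,4,6,8,10,12,14,16-octaen-1-ol | CC1=C[C@H](O)CC(C)(C)[C@H]1/C=C/C(C)=C/C=C/C(C)=C/C=C/C=C(C)/C=C/C=C(\CO)[Sn](CCCC)(CCCC)CCCC | intermediate
31 | siphonaxanthin, all-E-(3R,3'R,6'R)-3,19,3'-trihydroxy-7,8-dihydro-β,ε-caroten-8-one | CC1=C[C@H](O)CC(C)(C)[C@H]1/C=C/C(C)=C/C=C/C(C)=C/C=C/C=C(C)/C=C/C=C(\CO)C(=O)CC1=C(C)C[C@@H](O)CC1(C)C | target

Total step count: 19. Longest linear sequence: 10 steps (steps 8 to 15, then 18 and 19, from (R)-α-ionone).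

Steps most likely to fail

Step 5. The ketyl may be reduced further or dimerise by pinacol coupling before it cyclises, it may attack the α-carbon in the 5-exo sense, or the dienolate may be protonated at the γ-carbon. The fallback sets out from 8 and closes the same C3–C4 bond by a redox-neutral acyl-radical hydroacylation. Irradiation (365 nm) of 8 with (n-Bu4N)4W10O32 (tetrabutylammonium decatungstate, 2 mol%) in MeCN abstracts the formyl hydrogen, the nucleophilic acyl radical adds 6-endo to the δ-carbon of the dienoate, and back hydrogen transfer to C7 should give ethyl 2-(2,6,6-trimethyl-4-oxocyclohex-1-en-1-yl)acetate F1. NaBH4 in MeOH at −20 °C then reduces the ring ketone, and the route is rejoined at 9.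

Step 19. Transmetalation of the α-branched polyenylstannane may be slow, so that protodestannylation, decarbonylation of the acyl–palladium species or isomerisation of the polyene takes over. The fallback sets out from 11 and 28 and changes the order of bond formation. The thioester coupling is run on the small, unhindered stannane 28 (Pd2(dba)3, tri(2-furyl)phosphine, CuOP(O)Ph2, THF, rt) to give 1-(5-hydroxy-2,5-dihydrofuran-3-yl)-2-[(4R)-4-hydroxy-2,6,6-trimethylcyclohex-1-en-1-yl]ethan-1-one F2. The C11=C12 bond is then made last by Wittig reaction of F2 with the ylide generated from 24 (NaOMe, CH2Cl2/MeOH, −20 °C, then thermal Z to E equilibration), which comes back to the route at 31.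

Step 18. The lactol may dehydrate to the furan, or its open hydroxy-enal form may isomerise at the stannylated double bond before it is olefinated. The fallback sets out from 27 and makes the aldehyde partner as an open-chain silyl ether. Ring opening with Me(MeO)NH·HCl/AlMe3 should give (2E)-4-hydroxy-N-methoxy-N-methyl-3-(tributylstannyl)but-2-enamide F3. TBSCl/imidazole gives (2E)-4-{[tert-butyl(dimethyl)silyl]oxy}-N-methoxy-N-methyl-3-(tributylstannyl)but-2-enamide F4, and i-Bu2AlH at −78 °C gives (2E)-4-{[tert-butyl(dimethyl)silyl]oxy}-3-(tributylstannyl)but-2-enal F5. Wittig reaction with the ylide from 24 gives the primary tert-butyl(dimethyl)silyl ether of 30 F6, and Bu4NF buffered with AcOH removes the silyl group, so that the route is rejoined at 30.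

Further compounds
F1 | step 5 | ethyl 2-(2,6,6-trimethyl-4-oxocyclohex-1-en-1-yl)acetate | CCOC(=O)CC1=C(C)CC(=O)CC1(C)C
F2 | step 19 | 1-(5-hydroxy-2,5-dihydrofuran-3-yl)-2-[(4R)-4-hydroxy-2,6,6-trimethylcyclohex-1-en-1-yl]ethan-1-one | OC1OCC(=C1)C(=O)CC1=C(C)C[C@@H](O)CC1(C)C
F3 | step 18 | (2E)-4-hydroxy-N-methoxy-N-methyl-3-(tributylstannyl)but-2-enamide | CON(C)C(=O)/C=C(\CO)[Sn](CCCC)(CCCC)CCCC
F4 | step 18 | (2E)-4-{[tert-butyl(dimethyl)silyl]oxy}-N-methoxy-N-methyl-3-(tributylstannyl)but-2-enamide | CON(C)C(=O)/C=C(\CO[Si](C)(C)C(C)(C)C)[Sn](CCCC)(CCCC)CCCC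
F5 | step 18 | (2E)-4-{[tert-butyl(dimethyl)silyl]oxy}-3-(tributylstannyl)but-2-enal | O=C/C=C(\CO[Si](C)(C)C(C)(C)C)[Sn](CCCC)(CCCC)CCCC
F6 | step 18 | primary tert-butyl(dimethyl)silyl ether of 30 | CC1=C[C@H](O)CC(C)(C)[C@H]1/C=C/C(C)=C/C=C/C(C)=C/C=C/C=C(C)/C=C/C=C(\CO[Si](C)(C)C(C)(C)C)[Sn](CCCC)(CCCC)CCCC
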